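Atom labels used below (3,7-dioxabicyclo[3.3.0]octane): C1 and C5 ring-fusion carbinol carbons, C2 and C6 aryl-bearing carbons, O3 and O7 ring oxygens, C4 and C8 methylene carbons; ring A holds O3, ring B holds O7; Ar = 4-(benzyloxy)-3-methoxyphenyl.
Retrosynthesis: C4 and C8 are first raised to lactone carbonyls; then the C1–C5 bond and the lactone bonds O3–C4 and O7–C8 are cut together, which leaves two identical aryl-C3 halves; last, each half is cut at C1–C2 (C5–C6).
Enabling feature: a twofold axis passes through the C1–C5 bond, which joins two tertiary carbinol carbons (pinacol pattern), and each benzylic oxygen lies γ to the methylene carbon of the other half (γ-lactone pattern), so one reductive dimerisation can make the central bond and both oxolane rings.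
Forward: aldehyde 1 and diazo ester 2 give diazo alcohol 3, oxidation gives keto ester 4, SmI2 joins two molecules of 4 through their ketone carbons while rings A and B close as γ-lactones in the same flask (through 5 and 6 to 7), both lactones are reduced to ethers two-directionally (8, 9), and hydrogenolysis gives the target 10.
Stereochemistry: C2 and C6 (S) come from the chiral magnesium catalyst in step 1; C1 and C5 (R) are set in step 3 by chelation-controlled 1,2-induction from C2 and C6, and the cis ring fusion is enforced by the bicycle.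

Key step: step 3

Assumption: the enantiomer of ProPhenol (2,6-bis{[2-(hydroxydiphenylmethyl)pyrrolidin-1-yl]methyl}-4-methylphenol) is taken to be the one whose magnesium complex delivers the diazo ester to the Re face of the aldehyde, which gives the (S)-carbinol.

Step 1
Reactants: 1 4-(benzyloxy)-3-methoxybenzaldehyde; 2 ethyl diazoacetate
Product: 3 ethyl (3S)-3-Ar-2-diazo-3-hydroxypropanoate
Conditions: ProPhenol (10 mol %, enantiomer giving 3), n-Bu2Mg (20 mol %), cis-cyclopentane-1,2-diol (10 mol %), 2 (1.5 equiv), THF, −20 °C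
Reagents that add atoms: none
Why: The magnesium–ProPhenol complex deprotonates the diazo ester and holds the aldehyde in its chiral pocket so that the diazo carbon adds to the Re face of the formyl group (direct catalytic asymmetric aldol-type addition of a diazo ester), which sets the (S)-configured benzylic carbinol that becomes C2 and C6.

Step 2
Reactants: 3 ethyl (3S)-3-Ar-2-diazo-3-hydroxypropanoate
Product: 4 ethyl (3S)-3-Ar-3-hydroxy-2-oxopropanoate
Conditions: DMDO (acetone solution, 1.3 equiv), acetone, −20 to 0 °C; evaporate, azeotrope with toluene, use at once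
Reagents that add atoms: dimethyldioxirane (DMDO), CC1(C)OO1
Why: Oxygen-atom transfer from the dioxirane to the nucleophilic diazo carbon with loss of N2 gives the ketone under neutral, base-free conditions (known oxidation of α-diazo-β-hydroxy esters to β-hydroxy-α-keto esters), so the enolisable benzylic centre should keep its configuration and no new stereocentre arises.

Step 3
Reactants: 4 ethyl (3S)-3-Ar-3-hydroxy-2-oxopropanoate (two molecules)
Product: 7 (3S,3aR,6S,6aR)-3,6-bis[4-(benzyloxy)-3-methoxyphenyl]-3a,6a-dihydroxytetrahydro-1H,3H-furo[3,4-c]furan-1,4-dione, via pinacol tetrol diester 5 (not isolated), via monolactone ester 6 (not isolated)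
Conditions: SmI2 (0.1 M in THF, 1.1 equiv per molecule of 4) added slowly to 4 in THF, −78 °C to rt, no proton source; then aq. 1 M HCl, rt
Reagents that add atoms: none
Why: SmI2 (divalent samarium) transfers one electron to the ketone of each molecule of 4, the two samarium-bound ketyls (carbonyl carbons of reversed, now identical polarity) combine at C1 and C5 to the pinacolate 5, and each benzylic hydroxyl then attacks the ester on the neighbouring quaternary carbon with loss of ethanol (6, then 7). The closest known reaction type is the reductive pinacol homocoupling of α-keto esters and α-keto amides to 2,3-disubstituted tartaric acid derivatives, followed by ordinary γ-hydroxy-ester lactonisation. Ring A closes by 5-exo-trig attack of O3 on the C4 ester carbonyl and ring B in the same mode by O7 on C8; a bicyclo[3.3.0] bis-lactone can only be cis-fused. C1 and C5 are each set by 1,2-induction from the adjacent carbinol: trivalent samarium bridges the ketyl oxygen and the benzylic hydroxyl in a five-membered chelate, the aryl group shields one face of it and the new bond forms on the face of the benzylic hydrogen, which gives R at C1 and C5 from S at C2 and C6 and places each aryl group cis to the neighbouring tertiary hydroxyl. The step needs like union of the two halves and coupling instead of plain reduction: since both partners are the same enantiomer with the same facial bias the favoured union is the like one (an unlike pinacol cannot close the second lactone and is separated), and slow addition of SmI2 to concentrated 4 without a proton source keeps ketyl–ketyl coupling ahead of further reduction.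

Step 4
Reactants: 7 (3S,3aR,6S,6aR)-3,6-bis[4-(benzyloxy)-3-methoxyphenyl]-3a,6a-dihydroxytetrahydro-1H,3H-furo[3,4-c]furan-1,4-dione
Product: 8 (3S,3aR,6S,6aR)-3,6-bis[4-(benzyloxy)-3-methoxyphenyl]tetrahydro-1H,3H-furo[3,4-c]furan-1,3a,4,6a-tetrol (bis-lactol, anomer mixture at the two lactol carbons)
Conditions: DIBAL-H (6 equiv), CH2Cl2–THF, −78 °C; aq. potassium sodium tartrate
Reagents that add atoms: none
Why: Hydride addition to each lactone carbonyl gives an aluminium hemiacetal that is stable at −78 °C and releases the lactol on work-up (standard partial reduction of γ-lactones); the excess reagent covers the two free tertiary hydroxyls, and the new lactol centres at C4 and C8 do not matter because step 5 removes them.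

Step 5
Reactants: 8 (3S,3aR,6S,6aR)-3,6-bis[4-(benzyloxy)-3-methoxyphenyl]tetrahydro-1H,3H-furo[3,4-c]furan-1,3a,4,6a-tetrol
Product: 9 (1S,3aR,4S,6aR)-1,4-bis[4-(benzyloxy)-3-methoxyphenyl]tetrahydro-1H,3H-furo[3,4-c]furan-3a,6a-diol
Conditions: Et3SiH (10 equiv), BF3·OEt2 (4 equiv), CH2Cl2, −78 to −40 °C
Reagents that add atoms: none
Why: BF3 ionises each lactol hydroxyl to a five-membered oxocarbenium ion that takes hydride from Et3SiH (ionic hydrogenation of lactols to cyclic ethers), which turns C4 and C8 into methylenes without creating a stereocentre, and the low temperature is chosen to keep the benzylic C2–O3 and C6–O7 bonds from ionising.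

Step 6
Reactants: 9 (1S,3aR,4S,6aR)-1,4-bis[4-(benzyloxy)-3-methoxyphenyl]tetrahydro-1H,3H-furo[3,4-c]furan-3a,6a-diol
Product: 10 (1S,3aR,4S,6aR)-1,4-bis(4-hydroxy-3-methoxyphenyl)tetrahydro-1H,3H-furo[3,4-c]furan-3a,6a-diol
Conditions: H2 (1 atm), 10% Pd/C, EtOAc–MeOH, rt
Reagents that add atoms: none
Why: Hydrogenolysis of the two aryl benzyl ethers over Pd/C under neutral conditions at atmospheric pressure is much faster than cleavage of the benzylic C–O bonds of the oxolane rings, so both phenols should be freed with the four stereocentres untouched.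

Compound list
1 | 4-(benzyloxy)-3-methoxybenzaldehyde | O=Cc1ccc(OCc2ccccc2)c(OC)c1 | starting material
2 | ethyl diazoacetate | CCOC(=O)C=[N+]=[N-] | starting material
3 | ethyl (3S)-3-[4-(benzyloxy)-3-methoxyphenyl]-2-diazo-3-hydroxypropanoate | CCOC(=O)C(=[N+]=[N-])[C@@H](O)c1ccc(OCc2ccccc2)c(OC)c1 | intermediate
4 | ethyl (3S)-3-[4-(benzyloxy)-3-methoxyphenyl]-3-hydroxy-2-oxopropanoate | CCOC(=O)C(=O)[C@@H](O)c1ccc(OCc2ccccc2)c(OC)c1 | intermediate
5 | diethyl (2R,3R)-2,3-bis{(S)-[4-(benzyloxy)-3-methoxyphenyl](hydroxy)methyl}-2,3-dihydroxybutanedioate (formed as its samarium alkoxide) | CCOC(=O)[C@]([C@@H](O)c1ccc(OCc2ccccc2)c(OC)c1)(O)[C@@](O)(C(=O)OCC)[C@@H](O)c1ccc(OCc2ccccc2)c(OC)c1 | intermediate (not isolated)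
6 | ethyl (2S,3R,4R)-2-[4-(benzyloxy)-3-methoxyphenyl]-4-{(S)-[4-(benzyloxy)-3-methoxyphenyl](hydroxy)methyl}-3,4-dihydroxy-5-oxooxolane-3-carboxylate | CCOC(=O)[C@@]1(O)[C@H](c2ccc(OCc3ccccc3)c(OC)c2)OC(=O)[C@@]1(O)[C@@H](O)c1ccc(OCc2ccccc2)c(OC)c1 | intermediate (not isolated)
7 | (3S,3aR,6S,6aR)-3,6-bis[4-(benzyloxy)-3-methoxyphenyl]-3a,6a-dihydroxytetrahydro-1H,3H-furo[3,4-c]furan-1,4-dione | COc1cc([C@@H]2OC(=O)[C@@]3(O)[C@H](c4ccc(OCc5ccccc5)c(OC)c4)OC(=O)[C@@]23O)ccc1OCc1ccccc1 | intermediate
8 | (3S,3aR,6S,6aR)-3,6-bis[4-(benzyloxy)-3-methoxyphenyl]tetrahydro-1H,3H-furo[3,4-c]furan-1,3a,4,6a-tetrol (lactol carbons unspecified) | COc1cc([C@@H]2OC(O)[C@@]3(O)[C@H](c4ccc(OCc5ccccc5)c(OC)c4)OC(O)[C@@]23O)ccc1OCc1ccccc1 | intermediate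
9 | (1S,3aR,4S,6aR)-1,4-bis[4-(benzyloxy)-3-methoxyphenyl]tetrahydro-1H,3H-furo[3,4-c]furan-3a,6a-diol | COc1cc([C@@H]2OC[C@@]3(O)[C@H](c4ccc(OCc5ccccc5)c(OC)c4)OC[C@@]23O)ccc1OCc1ccccc1 | intermediate
10 | (1S,3aR,4S,6aR)-1,4-bis(4-hydroxy-3-methoxyphenyl)tetrahydro-1H,3H-furo[3,4-c]furan-3a,6a-diol | COc1cc([C@@H]2OC[C@@]3(O)[C@H](c4ccc(O)c(OC)c4)OC[C@@]23O)ccc1O | target

Total step count: 6. Longest linear sequence: 6 steps (1 to 10).

Steps most likely to fail

Step 3. The two ketyls may unite in the unlike sense or on the aryl-shielded face, and a ketyl may be reduced further and protonated, or lose its benzylic hydroxyl, before it finds a partner. The fallback makes the union intramolecular; it sets out from 3 and comes back at 7. Acylation of 3 with bromoacetyl bromide and pyridine should give the bromoacetate F1. N,N'-Ditosylhydrazine and DBU convert it into the diazoacetate F2. A second magnesium–ProPhenol addition of F2 to aldehyde 1, with ligand of the appropriate handedness, gives the bis-diazo hydroxy ester F3, and DMDO oxidises both diazo groups to the ester-tethered bis(α-keto ester) F4. SmI2 then closes ring B by a five-membered-ring pinacol coupling of C1 with C5 (cis-diol enforced by the ring, C2 hydroxyl chelation as before), and O3 lactonises onto the remaining ethyl ester, which gives 7.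

Step 5. The Lewis acid may ionise the electron-rich benzylic C2–O3 and C6–O7 bonds, with epimerisation at C2 and C6 or reductive ring opening, and the lactol may open and be reduced to an acyclic diol. The fallback sets out from 7 and comes back at 9, replacing steps 4 and 5 at the cost of re-forming the two O–CH2 bonds. LiAlH4 reduces both lactones to the hexol F5. TsCl and Et3N with catalytic Bu2SnO sulfonylate only the two primary hydroxyls to give the bis-tosylate F6. K2CO3 in MeOH lets each tertiary alkoxide displace its neighbouring tosylate to give the bis-epoxide F7. With a trace of PPTS each benzylic hydroxyl opens the epoxide on the far quaternary carbon at its CH2 terminus (five-membered ring closure, C1, C2, C5 and C6 untouched), which gives 9.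

Step 1. The electron-rich aldehyde may add slowly and the catalyst may discriminate its faces incompletely; any enantiomeric impurity in 3 is carried into unlike pairs in step 3. The fallback sets out from 1 and 2 and comes back at 3. DBU-catalysed addition of 2 to 1 in MeCN gives the racemic diazo alcohol F8, and preparative chromatography on a chiral stationary phase separates 3 from its (R)-enantiomer F9.

Further compounds
F1 | step 3 | ethyl (3S)-3-[4-(benzyloxy)-3-methoxyphenyl]-3-(2-bromoacetoxy)-2-diazopropanoate | CCOC(=O)C(=[N+]=[N-])[C@@H](OC(=O)CBr)c1ccc(OCc2ccccc2)c(OC)c1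
F2 | step 3 | ethyl (3S)-3-[4-(benzyloxy)-3-methoxyphenyl]-2-diazo-3-(2-diazoacetoxy)propanoate | CCOC(=O)C(=[N+]=[N-])[C@@H](OC(=O)C=[N+]=[N-])c1ccc(OCc2ccccc2)c(OC)c1
F3 | step 3 | ethyl (3S)-3-[4-(benzyloxy)-3-methoxyphenyl]-3-{[(3S)-3-[4-(benzyloxy)-3-methoxyphenyl]-2-diazo-3-hydroxypropanoyl]oxy}-2-diazopropanoate | CCOC(=O)C(=[N+]=[N-])[C@@H](OC(=O)C(=[N+]=[N-])[C@@H](O)c1ccc(OCc2ccccc2)c(OC)c1)c1ccc(OCc2ccccc2)c(OC)c1
F4 | step 3 | ethyl (3S)-3-[4-(benzyloxy)-3-methoxyphenyl]-3-{[(3S)-3-[4-(benzyloxy)-3-methoxyphenyl]-3-hydroxy-2-oxopropanoyl]oxy}-2-oxopropanoate | CCOC(=O)C(=O)[C@@H](OC(=O)C(=O)[C@@H](O)c1ccc(OCc2ccccc2)c(OC)c1)c1ccc(OCc2ccccc2)c(OC)c1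
F5 | step 5 | (2R,3R)-2,3-bis{(S)-[4-(benzyloxy)-3-methoxyphenyl](hydroxy)methyl}butane-1,2,3,4-tetrol | OC[C@]([C@@H](O)c1ccc(OCc2ccccc2)c(OC)c1)(O)[C@@](O)(CO)[C@@H](O)c1ccc(OCc2ccccc2)c(OC)c1
F6 | step 5 | (2R,3R)-2,3-bis{(S)-[4-(benzyloxy)-3-methoxyphenyl](hydroxy)methyl}-2,3-dihydroxybutane-1,4-diyl bis(4-methylbenzenesulfonate) | Cc1ccc(cc1)S(=O)(=O)OC[C@]([C@@H](O)c1ccc(OCc2ccccc2)c(OC)c1)(O)[C@@](O)(COS(=O)(=O)c1ccc(C)cc1)[C@@H](O)c1ccc(OCc2ccccc2)c(OC)c1
F7 | step 5 | (2R,2'R)-2,2'-bis{(S)-[4-(benzyloxy)-3-methoxyphenyl](hydroxy)methyl}-2,2'-bioxirane | O[C@@H](c1ccc(OCc2ccccc2)c(OC)c1)[C@]1(CO1)[C@@]1(CO1)[C@@H](O)c1ccc(OCc2ccccc2)c(OC)c1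
F8 | step 1 | ethyl 3-[4-(benzyloxy)-3-methoxyphenyl]-2-diazo-3-hydroxypropanoate (racemic) | CCOC(=O)C(=[N+]=[N-])C(O)c1ccc(OCc2ccccc2)c(OC)c1
F9 | step 1 | ethyl (3R)-3-[4-(benzyloxy)-3-methoxyphenyl]-2-diazo-3-hydroxypropanoate | CCOC(=O)C(=[N+]=[N-])[C@H](O)c1ccc(OCc2ccccc2)c(OC)c1
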